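## Retrosynthetic overview

Disconnections are listed in the order in which the bonds are made. Ring A is the ketone-bearing ring, ring B the 4-methoxyphenyl ring.

1. Ring A is bought as 4-hydroxy-2-methoxybenzaldehyde 1. C5–I is made first (1 → 2), then C5–prenyl by Stille coupling with prenylstannane 3 (2 → 4).
2. Key disconnection, made last: the C1(=O)–C2(OH) bond, cut into ring A aldehyde 4 (acyl-anion donor) and ring B aldehyde 5 (acceptor). A chiral carbene-catalysed crossed acyloin reaction joins them and sets the only stereocentre (2S) of target 6.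
3. No ring is formed in the route: both benzene rings come intact from 1 and 5, and no protecting group is used.

Assumption: the thiazolium salt of step 3 is a new catalyst design and is not numbered as a route compound. It is 3-(cis-2-hydroxy-2,3-dihydro-1H-inden-1-yl)-4,5-dimethyl-1,3-thiazol-3-ium tetrafluoroborate, SMILES (hand of the salt not drawn) Cc1sc[n+](c1C)C1c2ccccc2CC1O.F[B-](F)(F)F, made from commercial cis-1-amino-2-indanol by N-formylation, thionation, condensation with 3-chlorobutan-2-one and anion exchange. Its sense of induction is checked in the first run, and the aminoindanol enantiomer is chosen to deliver the (S)-ketol. Aldehyde 5 is used freshly distilled.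

## Route

Step 1
Reactants: 1 4-hydroxy-2-methoxybenzaldehyde
Product: 2 4-hydroxy-5-iodo-2-methoxybenzaldehyde
Conditions: NIS (1.05 equiv), CF3CO2H (10 mol%), MeCN, 0 °C to rt
Reagents that add atoms: N-iodosuccinimide, O=C1CCC(=O)N1I
Why: Electrophilic aromatic substitution (iodination of a phenol): C5 is ortho to OH and para to OMe and is open, whereas C3 is wedged between both oxygens, so one iodine enters at C5; the aldehyde is inert and no stereocentre is involved.

Step 2
Reactants: 2 4-hydroxy-5-iodo-2-methoxybenzaldehyde; 3 tributyl(3-methylbut-2-en-1-yl)stannane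
Product: 4 4-hydroxy-2-methoxy-5-(3-methylbut-2-en-1-yl)benzaldehyde
Conditions: Pd(PPh3)4 (5 mol%), DMF, 90 °C, argon
Reagents that add atoms: none
Why: Migita–Kosugi–Stille coupling: zerovalent palladium inserts into the C–I bond, the prenyl group passes from tin to palladium, and reductive elimination at the unhindered primary allyl terminus gives the linear prenyl arene under neutral conditions that leave phenol and aldehyde untouched; no stereocentre.

Step 3
Reactants: 4 4-hydroxy-2-methoxy-5-(3-methylbut-2-en-1-yl)benzaldehyde; 5 2-(4-methoxyphenyl)acetaldehyde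
Product: 6 Lespeflorin C4 = (2S)-2-hydroxy-1-[4-hydroxy-2-methoxy-5-(3-methylbut-2-en-1-yl)phenyl]-3-(4-methoxyphenyl)propan-1-one
Conditions: 3-(cis-2-hydroxy-2,3-dihydro-1H-inden-1-yl)-4,5-dimethyl-1,3-thiazol-3-ium tetrafluoroborate (10 mol%, the enantiomer that delivers (S)-6), i-Pr2NEt (20 mol%), THF, 0 to 20 °C, argon, 5 (2 equiv) added over 10 h
Reagents that add atoms: none
Why: Proposed new method: an enantioselective crossed acyloin (cross-benzoin) reaction between an aryl aldehyde as acyl-anion donor and an unbranched, enolisable arylacetaldehyde as acceptor, run with a new protic chiral thiazolium precatalyst; mechanistic reasoning: the thiazol-2-ylidene adds to 4 and the benzylic C–H of the adduct is removed (the phenol of 4 acts as proton shuttle) to give a Breslow enaminol that is conjugated with the electron-rich ring A and so strongly nucleophilic, while the carbonyl of 4 (para-hydroxy, ortho-methoxy) is a poor acceptor and that of 5, kept dilute by slow addition, is a good one, so the C1–C2 bond forms with 5; the indanol OH of the catalyst hydrogen-bonds the carbonyl oxygen of 5 and the indane arene shields the other face of the enaminol, so with the catalyst of the appropriate handedness 5 is attacked on its Re face and the (S)-carbinol forms, after which the adduct collapses to 6 and free carbene, all atoms of 4 and 5 end up in 6, and the electron-rich aryl ketone of 6 is not attacked again, which keeps the step under kinetic control; closest known reaction types: the racemic thiazolium-catalysed crossed acyloin condensation of aryl aldehydes (donors) with aliphatic aldehydes (acceptors), which is also the selectivity of thiamine-dependent carboligases, and the enantioselective homo-benzoin condensation with protic chiral triazolium salts.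

## Compound list

1 | 4-hydroxy-2-methoxybenzaldehyde | COc1cc(O)ccc1C=O | starting material
2 | 4-hydroxy-5-iodo-2-methoxybenzaldehyde | COc1cc(O)c(I)cc1C=O | intermediate
3 | tributyl(3-methylbut-2-en-1-yl)stannane | CCCC[Sn](CCCC)(CCCC)CC=C(C)C | starting material
4 | 4-hydroxy-2-methoxy-5-(3-methylbut-2-en-1-yl)benzaldehyde | COc1cc(O)c(CC=C(C)C)cc1C=O | intermediate
5 | 2-(4-methoxyphenyl)acetaldehyde | COc1ccc(CC=O)cc1 | starting material
6 | Lespeflorin C4 = (2S)-2-hydroxy-1-[4-hydroxy-2-methoxy-5-(3-methylbut-2-en-1-yl)phenyl]-3-(4-methoxyphenyl)propan-1-one | COc1ccc(C[C@H](O)C(=O)c2cc(CC=C(C)C)c(O)cc2OC)cc1 | target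

## Step count and risks

Total steps: 3. Longest linear sequence: 3 steps (1 → 2 → 4 → 6).

**Step 3 (the proposed new reaction).** It can fail in four ways:
- The donor and acceptor roles invert and give the isomeric ketol with the carbinol on ring A; a thiazolylidene was chosen because N-aryl triazolylidenes are known to favour that inverted connectivity.
- Aldehyde 5 consumes itself by aldol or homo-acyloin reaction.
- The new catalyst gives only modest ee.
- The ketol racemises if the base load is raised.

The fallback uses known chemistry and changes the approach from acyl-anion coupling to enolate alkylation under chiral phase-transfer catalysis. It sets out from 4 and comes back to the route at 6. Silylation of 4 (i-Pr3SiCl, imidazole, DMF, rt) gives 2-methoxy-5-(3-methylbut-2-en-1-yl)-4-[(triisopropylsilyl)oxy]benzaldehyde F1. Carbene-catalysed hydroxymethylation with paraformaldehyde (3-benzyl-5-(2-hydroxyethyl)-4-methylthiazolium chloride 10 mol%, i-Pr2NEt, THF, 60 °C), in which formaldehyde can only be the acceptor, gives 2-hydroxy-1-{2-methoxy-5-(3-methylbut-2-en-1-yl)-4-[(triisopropylsilyl)oxy]phenyl}ethan-1-one F2. Acid-free O-benzhydrylation (diphenylmethyl 2,2,2-trichloroacetimidate, toluene, 110 °C) gives 2-(diphenylmethoxy)-1-{2-methoxy-5-(3-methylbut-2-en-1-yl)-4-[(triisopropylsilyl)oxy]phenyl}ethan-1-one F3. Asymmetric phase-transfer alkylation of this aryl ketone glycolate with 4-methoxybenzyl bromide (O-allyl-N-(2,3,4-trifluorobenzyl)hydrocinchonidinium bromide 10 mol%, CsOH·H2O, CH2Cl2/hexane 1:1, −35 °C) sets the (S) centre and gives (2S)-2-(diphenylmethoxy)-3-(4-methoxyphenyl)-1-{2-methoxy-5-(3-methylbut-2-en-1-yl)-4-[(triisopropylsilyl)oxy]phenyl}propan-1-one F4. The cinchonidine-derived cation is the one that gives the (S) series in this reaction class, and ee can be raised by recrystallisation. The benzhydryl ether is then cleaved (CF3CO2H/CH2Cl2 1:4, anisole 20 equiv, 0 °C) while the silyl ether stays on, so that the prenyl group cannot close onto a free phenol. This gives (2S)-2-hydroxy-3-(4-methoxyphenyl)-1-{2-methoxy-5-(3-methylbut-2-en-1-yl)-4-[(triisopropylsilyl)oxy]phenyl}propan-1-one F5. Finally Bu4NF buffered with AcOH (THF, 0 °C) frees the phenol and gives 6.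

**Step 2 (Stille prenylation).** Risks are allyl transposition to the branched 1,1-dimethylallyl isomer, loss of iodine by reduction, and sluggish coupling next to the free phenol. The fallback builds the prenyl group in two stages instead of transferring it whole. It sets out from 2 and comes back to the route at 4. Stille allylation with allyltributylstannane (Pd(PPh3)4, DMF, 80 °C), where no regiochemical question arises, gives 4-hydroxy-2-methoxy-5-(prop-2-en-1-yl)benzaldehyde F6. Olefin cross-metathesis with 2-methylbut-2-ene as co-solvent (second-generation Grubbs catalyst RuCl2(=CHPh)(PCy3)(H2IMes) 5 mol%, CH2Cl2, 40 °C) then converts the allyl into the prenyl group of 4 with loss of propene.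

**Step 1 (iodination).** Risks are some attack at C3 and double iodination. The fallback gives up halogenation and cross-coupling and moves the prenyl group from oxygen to carbon. It sets out from 1 and comes back to the route at 4, so 2 and step 2 are bypassed. O-Prenylation (1-bromo-3-methylbut-2-ene, K2CO3, acetone, 56 °C) gives 2-methoxy-4-[(3-methylbut-2-en-1-yl)oxy]benzaldehyde F7. An acid-clay-promoted 1,3-shift (montmorillonite K10, an acid aluminosilicate clay of idealised formula Al2O3·4SiO2·H2O, CH2Cl2, 0 °C to rt) then moves the prenyl group to the open ortho carbon C5 and gives 4. The minor C3 isomer and chroman by-product are removed by chromatography.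

## Further compounds

F1 | step 3 | 2-methoxy-5-(3-methylbut-2-en-1-yl)-4-[(triisopropylsilyl)oxy]benzaldehyde | COc1cc(O[Si](C(C)C)(C(C)C)C(C)C)c(CC=C(C)C)cc1C=O
F2 | step 3 | 2-hydroxy-1-{2-methoxy-5-(3-methylbut-2-en-1-yl)-4-[(triisopropylsilyl)oxy]phenyl}ethan-1-one | COc1cc(O[Si](C(C)C)(C(C)C)C(C)C)c(CC=C(C)C)cc1C(=O)CO
F3 | step 3 | 2-(diphenylmethoxy)-1-{2-methoxy-5-(3-methylbut-2-en-1-yl)-4-[(triisopropylsilyl)oxy]phenyl}ethan-1-one | COc1cc(O[Si](C(C)C)(C(C)C)C(C)C)c(CC=C(C)C)cc1C(=O)COC(c1ccccc1)c1ccccc1
F4 | step 3 | (2S)-2-(diphenylmethoxy)-3-(4-methoxyphenyl)-1-{2-methoxy-5-(3-methylbut-2-en-1-yl)-4-[(triisopropylsilyl)oxy]phenyl}propan-1-one | COc1ccc(C[C@H](OC(c2ccccc2)c2ccccc2)C(=O)c2cc(CC=C(C)C)c(O[Si](C(C)C)(C(C)C)C(C)C)cc2OC)cc1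
F5 | step 3 | (2S)-2-hydroxy-3-(4-methoxyphenyl)-1-{2-methoxy-5-(3-methylbut-2-en-1-yl)-4-[(triisopropylsilyl)oxy]phenyl}propan-1-one | COc1ccc(C[C@H](O)C(=O)c2cc(CC=C(C)C)c(O[Si](C(C)C)(C(C)C)C(C)C)cc2OC)cc1
F6 | step 2 | 4-hydroxy-2-methoxy-5-(prop-2-en-1-yl)benzaldehyde | COc1cc(O)c(CC=C)cc1C=O
F7 | step 1 | 2-methoxy-4-[(3-methylbut-2-en-1-yl)oxy]benzaldehyde | COc1cc(OCC=C(C)C)ccc1C=O
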